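**Plan**

Rings: A = terminal 2,4-dihydroxyphenyl ketone ring (C1 ketone, C2 and C4 OH); B = phenol ring of the biaryl (C1 CH2CH2CO arm to ring A, C3 ring C, C4 OH); C = resorcinol ring of the biaryl (C1 ring B, C3 ketone of the arm to ring D, C4 and C6 OH); D = 4-hydroxyphenyl ring.
Enabling feature: each ketone carbon is bonded to a ring carbon next to a phenolic oxygen (C1 of ring A beside the C2 hydroxyl, C3 of ring C beside the C4 hydroxyl), so both aryl–C(=O) bonds can be traced back to O-acyl bonds of phenyl esters.
Retrosynthesis cuts, in order: the four O–CH3 bonds of a tetramethyl ether; the C1(ring A)–CO and C3(ring C)–CO bonds (back to one bis(aryl ester)); the biaryl bond C3(ring B)–C1(ring C); the two ester C–O bonds.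
Forward: no ring is built. Ring D is joined to ring C and ring B to ring A by esterification, rings B and C by borylation and Suzuki coupling, then one irradiation shifts both acyl groups from O to C, and demethylation finishes.
Stereochemistry: the target has no stereocentre and no stereogenic double bond, and the biaryl axis rotates freely, so nothing has to be set.

Key step: step 5

Remark: 4-bromo-3-methoxyphenol and 3-(3-bromo-4-methoxyphenyl)propanoic acid are taken as purchasable catalogue compounds.

**Route**

Step 1
Reactants: 1 4-bromo-3-methoxyphenol; 2 3-(4-methoxyphenyl)propanoic acid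
Product: 3 4-bromo-3-methoxyphenyl 3-(4-methoxyphenyl)propanoate
Conditions: DCC (1.1 equiv), DMAP (0.1 equiv), CH2Cl2, 0 °C to rt
Reagents that add atoms: none
Why: Steglich esterification, in which DMAP relays the acyl group from the DCC-activated acid to the phenol under neutral conditions that leave the aryl bromide and the methyl ethers untouched.

Step 2
Reactants: 4 3-(3-bromo-4-methoxyphenyl)propanoic acid; 5 3-methoxyphenol
Product: 6 3-methoxyphenyl 3-(3-bromo-4-methoxyphenyl)propanoate
Conditions: DCC (1.1 equiv), DMAP (0.1 equiv), CH2Cl2, 0 °C to rt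
Reagents that add atoms: none
Why: A second Steglich esterification joins the ring B acid to the ring A phenol, and the bromide ortho to the methoxy group is inert to carbodiimide and DMAP.

Step 3
Reactants: 6 3-methoxyphenyl 3-(3-bromo-4-methoxyphenyl)propanoate
Product: 7 3-methoxyphenyl 3-[4-methoxy-3-(4,4,5,5-tetramethyl-1,3,2-dioxaborolan-2-yl)phenyl]propanoate
Conditions: B2pin2 (1.2 equiv), Pd(dppf)Cl2 (3 mol%), KOAc (3 equiv), 1,4-dioxane, 85 °C
Reagents that add atoms: bis(pinacolato)diboron, CC1(C)OB(OC1(C)C)B1OC(C)(C)C(C)(C)O1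
Why: Miyaura borylation, in which the aryl bromide adds oxidatively to zerovalent palladium and the acetate-activated diboron transmetallates, while the weak base KOAc should neither cleave the phenyl ester nor trigger homocoupling.

Step 4
Reactants: 7 3-methoxyphenyl 3-[4-methoxy-3-(4,4,5,5-tetramethyl-1,3,2-dioxaborolan-2-yl)phenyl]propanoate; 3 4-bromo-3-methoxyphenyl 3-(4-methoxyphenyl)propanoate
Product: 8 3-methoxyphenyl 3-{4-methoxy-3-[2-methoxy-4-(3-(4-methoxyphenyl)propanoyloxy)phenyl]phenyl}propanoate
Conditions: Pd(OAc)2 (3 mol%), SPhos (6 mol%), CsF (3 equiv), anhydrous 1,4-dioxane, 85 °C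
Reagents that add atoms: none
Why: Suzuki–Miyaura coupling in which fluoride activates the pinacol boronate without hydroxide or alkoxide, so both phenyl esters should survive, and the bulky electron-rich ligand SPhos suits the 2,2'-dimethoxy-substituted biaryl bond.

Step 5
Reactants: 8 3-methoxyphenyl 3-{4-methoxy-3-[2-methoxy-4-(3-(4-methoxyphenyl)propanoyloxy)phenyl]phenyl}propanoate
Product: 11 1-(2-hydroxy-4-methoxyphenyl)-3-{3-[4-hydroxy-2-methoxy-5-(3-(4-methoxyphenyl)propanoyl)phenyl]-4-methoxyphenyl}propan-1-one, via ring C monoketone 9 (not isolated), via ring A monoketone 10 (not isolated)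
Conditions: hν 254 nm (low-pressure Hg lamps, quartz flow coil), degassed MeCN (5 mM), 20 °C
Reagents that add atoms: none
Why: Double photo-Fries rearrangement: excitation near 254 nm breaks each ArO–C(=O) bond homolytically from the singlet state, the aryloxyl/acyl radical pair recombines inside the solvent cage at a ring carbon ortho or para to the oxygen, and the cyclohexadienone formed tautomerises to the phenol; either ester may react first, so monoketones 9 and 10 both lie on the way to 11. The closest known reaction type is the photo-Fries conversion of aryl 3-arylpropanoates into 2'-hydroxydihydrochalcones, in which the primary acyl radical loses CO too slowly to compete with recombination. No ring is closed and no stereocentre is created. Because the acyl group is handed over within the cage, each one stays on the ring whose oxygen carried it, which a Lewis acid Fries reaction through free acylium ions would not ensure for two different esters. The step needs site selectivity: on ring C the para carbon C1 is occupied by ring B and C5 is flanked by two oxygen substituents, which leaves C3, and on ring A the open ortho carbon C1 (para to the C4 methoxy group) is preferred over C3 between the two oxygens, while attack at the para carbon would still give a 1-acyl-2,4-dioxygenated ring that the final demethylation turns into the same ring A. The ortho-hydroxyaryl ketones are photostable through excited-state proton transfer, so long irradiation of a dilute flowing solution should push the second shift despite the inner-filter effect.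

Step 6
Reactants: 11 1-(2-hydroxy-4-methoxyphenyl)-3-{3-[4-hydroxy-2-methoxy-5-(3-(4-methoxyphenyl)propanoyl)phenyl]-4-methoxyphenyl}propan-1-one
Product: 12 1-(2,4-dihydroxyphenyl)-3-{3-[2,4-dihydroxy-5-(3-(4-hydroxyphenyl)propanoyl)phenyl]-4-hydroxyphenyl}propan-1-one
Conditions: BBr3 (10 equiv), CH2Cl2, −78 °C to rt; then H2O, 0 °C
Reagents that add atoms: none
Why: BBr3 cleavage of aryl methyl ethers, in which each ether oxygen binds boron and bromide removes the methyl group by SN2, the two ketones being held as boron chelates of their ortho hydroxyls until the aqueous quench releases all six phenols.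

**Compound list**

1 | 4-bromo-3-methoxyphenol | COc1cc(O)ccc1Br | starting material
2 | 3-(4-methoxyphenyl)propanoic acid | COc1ccc(CCC(=O)O)cc1 | starting material
3 | 4-bromo-3-methoxyphenyl 3-(4-methoxyphenyl)propanoate | COc1ccc(CCC(=O)Oc2ccc(Br)c(OC)c2)cc1 | intermediate
4 | 3-(3-bromo-4-methoxyphenyl)propanoic acid | COc1ccc(CCC(=O)O)cc1Br | starting material
5 | 3-methoxyphenol | COc1cccc(O)c1 | starting material
6 | 3-methoxyphenyl 3-(3-bromo-4-methoxyphenyl)propanoate | COc1cccc(OC(=O)CCc2ccc(OC)c(Br)c2)c1 | intermediate
7 | 3-methoxyphenyl 3-[4-methoxy-3-(4,4,5,5-tetramethyl-1,3,2-dioxaborolan-2-yl)phenyl]propanoate | COc1cccc(OC(=O)CCc2ccc(OC)c(B3OC(C)(C)C(C)(C)O3)c2)c1 | intermediate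
8 | 3-methoxyphenyl 3-{4-methoxy-3-[2-methoxy-4-(3-(4-methoxyphenyl)propanoyloxy)phenyl]phenyl}propanoate | COc1cccc(OC(=O)CCc2ccc(OC)c(-c3ccc(OC(=O)CCc4ccc(OC)cc4)cc3OC)c2)c1 | intermediate
9 | 3-methoxyphenyl 3-{3-[4-hydroxy-2-methoxy-5-(3-(4-methoxyphenyl)propanoyl)phenyl]-4-methoxyphenyl}propanoate (ring C monoketone) | COc1cccc(OC(=O)CCc2ccc(OC)c(-c3cc(C(=O)CCc4ccc(OC)cc4)c(O)cc3OC)c2)c1 | intermediate
10 | 4-{5-[3-(2-hydroxy-4-methoxyphenyl)-3-oxopropyl]-2-methoxyphenyl}-3-methoxyphenyl 3-(4-methoxyphenyl)propanoate (ring A monoketone) | O=C(CCc1ccc(OC)c(-c2ccc(OC(=O)CCc3ccc(OC)cc3)cc2OC)c1)c1ccc(OC)cc1O | intermediate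
11 | 1-(2-hydroxy-4-methoxyphenyl)-3-{3-[4-hydroxy-2-methoxy-5-(3-(4-methoxyphenyl)propanoyl)phenyl]-4-methoxyphenyl}propan-1-one | O=C(CCc1ccc(OC)c(-c2cc(C(=O)CCc3ccc(OC)cc3)c(O)cc2OC)c1)c1ccc(OC)cc1O | intermediate
12 | 1-(2,4-dihydroxyphenyl)-3-{3-[2,4-dihydroxy-5-(3-(4-hydroxyphenyl)propanoyl)phenyl]-4-hydroxyphenyl}propan-1-one | O=C(CCc1ccc(O)c(-c2cc(C(=O)CCc3ccc(O)cc3)c(O)cc2O)c1)c1ccc(O)cc1O | target

**Step count**

Total: 6 steps. Longest linear sequence: 5 steps (steps 2, 3, 4, 5, 6 from acid 4).

**Steps most likely to fail**

Step 5. The second acyl shift may stall because the hydroxyaryl ketone formed first sits in the same molecule, absorbs the light and dissipates it. Radical pairs may also escape the cage and end as phenols, and some recombination may occur at the carbon between the two oxygens. The fallback gives up the acyl shift and forms both aryl–carbonyl bonds by Friedel–Crafts acylation of dimethoxyarenes. It sets out from acid 4. Direct acylation of an excess of 1,3-dimethoxybenzene with 4 in P2O5/MeSO3H at rt should outrun indanone formation and give 3-(3-bromo-4-methoxyphenyl)-1-(2,4-dimethoxyphenyl)propan-1-one F1, by attack para to one methoxy group and ortho to the other. Suzuki coupling of F1 with (2,4-dimethoxyphenyl)boronic acid (Pd(dppf)Cl2, K2CO3, dioxane/H2O, 90 °C; no base-labile ester is present) should give 1-(2,4-dimethoxyphenyl)-3-[3-(2,4-dimethoxyphenyl)-4-methoxyphenyl]propan-1-one F2. Acylation of F2 with acid 2 in the same medium should go to the most electron-rich ring, at the ring C carbon para to one methoxy group and ortho to the other, and give the hexamethyl ether 1-(2,4-dimethoxyphenyl)-3-{3-[2,4-dimethoxy-5-(3-(4-methoxyphenyl)propanoyl)phenyl]-4-methoxyphenyl}propan-1-one F3. BBr3 in CH2Cl2 then cleaves the six methyl ethers, and the fallback comes back to the route at target 12.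

Step 4. The phenyl esters may be cleaved or transacylated by the base, the ortho-methoxy boronate may lose boron by protodeboronation, and transmetallation may be slow under anhydrous fluoride conditions. The fallback forms the biaryl bond before either phenyl ester exists. It sets out from acid 4 and phenol 1 and returns at bis(ester) 8.
- Acid 4 with 2-methylpropene and catalytic H2SO4 in CH2Cl2 should give tert-butyl 3-(3-bromo-4-methoxyphenyl)propanoate F4.
- Miyaura borylation (B2pin2, Pd(dppf)Cl2, KOAc, dioxane) should give tert-butyl 3-[4-methoxy-3-(4,4,5,5-tetramethyl-1,3,2-dioxaborolan-2-yl)phenyl]propanoate F5.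
- Suzuki coupling of F5 with free phenol 1 under ordinary aqueous conditions (Pd(dppf)Cl2, K2CO3, dioxane/H2O, 90 °C), which the tert-butyl ester tolerates, should give tert-butyl 3-[3-(4-hydroxy-2-methoxyphenyl)-4-methoxyphenyl]propanoate F6.
- Steglich esterification of F6 with acid 2 (DCC, DMAP) should give tert-butyl 3-{4-methoxy-3-[2-methoxy-4-(3-(4-methoxyphenyl)propanoyloxy)phenyl]phenyl}propanoate F7.
- CF3CO2H in CH2Cl2 should remove the tert-butyl group without touching the phenyl ester and give 3-{4-methoxy-3-[2-methoxy-4-(3-(4-methoxyphenyl)propanoyloxy)phenyl]phenyl}propanoic acid F8.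
- Steglich esterification of F8 with phenol 5 then gives 8.

Step 6. Cleavage of four methyl ethers may stop short on a substrate that ties up BBr3 in two ketone chelates, partly dealkylated borates may precipitate, and the electron-rich hexaphenol may oxidise in air during work-up. The fallback changes the mode of C–O cleavage from Lewis acid activation to nucleophilic dealkylation under basic, reducing conditions. It sets out from 11, which is heated with NaSEt (from EtSH and NaH) in DMF at 130–150 °C so that thiolate removes each methyl group by SN2 at carbon, the ketones being protected as their phenoxide-conjugated forms. Acidification under argon returns to the route at target 12. No new compound lies on this path.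

**Further compounds**

F1 | step 5 | 3-(3-bromo-4-methoxyphenyl)-1-(2,4-dimethoxyphenyl)propan-1-one | COc1ccc(C(=O)CCc2ccc(OC)c(Br)c2)c(OC)c1
F2 | step 5 | 1-(2,4-dimethoxyphenyl)-3-[3-(2,4-dimethoxyphenyl)-4-methoxyphenyl]propan-1-one | COc1ccc(C(=O)CCc2ccc(OC)c(-c3ccc(OC)cc3OC)c2)c(OC)c1
F3 | step 5 | 1-(2,4-dimethoxyphenyl)-3-{3-[2,4-dimethoxy-5-(3-(4-methoxyphenyl)propanoyl)phenyl]-4-methoxyphenyl}propan-1-one | COc1ccc(C(=O)CCc2ccc(OC)c(-c3cc(C(=O)CCc4ccc(OC)cc4)c(OC)cc3OC)c2)c(OC)c1
F4 | step 4 | tert-butyl 3-(3-bromo-4-methoxyphenyl)propanoate | COc1ccc(CCC(=O)OC(C)(C)C)cc1Br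
F5 | step 4 | tert-butyl 3-[4-methoxy-3-(4,4,5,5-tetramethyl-1,3,2-dioxaborolan-2-yl)phenyl]propanoate | COc1ccc(CCC(=O)OC(C)(C)C)cc1B1OC(C)(C)C(C)(C)O1
F6 | step 4 | tert-butyl 3-[3-(4-hydroxy-2-methoxyphenyl)-4-methoxyphenyl]propanoate | COc1ccc(CCC(=O)OC(C)(C)C)cc1-c1ccc(O)cc1OC
F7 | step 4 | tert-butyl 3-{4-methoxy-3-[2-methoxy-4-(3-(4-methoxyphenyl)propanoyloxy)phenyl]phenyl}propanoate | COc1ccc(CCC(=O)Oc2ccc(-c3cc(CCC(=O)OC(C)(C)C)ccc3OC)c(OC)c2)cc1
F8 | step 4 | 3-{4-methoxy-3-[2-methoxy-4-(3-(4-methoxyphenyl)propanoyloxy)phenyl]phenyl}propanoic acid | COc1ccc(CCC(=O)Oc2ccc(-c3cc(CCC(=O)O)ccc3OC)c(OC)c2)cc1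
F0 | step 6 | none | none
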